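**Retrosynthetic overview**

1. Ring locants used in the text: C1 = oxirane carbon bearing CH2OBz, C2 = CH(OBz), C3 = CH(OH), C4=C5 = alkene, C6 = oxirane CH. The target is read as the mono-epoxide of a 1,3-diene C1=C6–C5=C4 with cis oxygens on C2 and C3, all three ring oxygens being on one face.
2. Key disconnection: the cyclohexene ring is closed through the C3–C4 bond, made together with C1–C2, in a catalytic enantioselective inverse-electron-demand Diels–Alder reaction of methyl 2-oxo-2H-pyran-3-carboxylate (a dearomatised heteroarene) with 2,2-dimethyl-1,3-dioxole.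
3. Feature that makes this possible: ring atoms C1, C6, C5, C4 and the exocyclic carbon on C1 have the connectivity of C3–C6 and the ester of the pyrone once its O–C(=O) unit is lost, and the cis-C2/C3 oxygens are those of a ring-locked cis-enediol. The lactone ring C1–C(=O)–O–C4 is a temporary ring, expelled later as CO2.
4. Ring order: carbocycle first (with the temporary lactone and dioxolane rings), then loss of the lactone ring by retro-Diels–Alder reaction, then the oxirane ring last, by epoxidation directed from the C2 hydroxyl, so that C1 and C6 are relayed from the catalyst-set C2/C3.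
5. Functional-group end game: acetonide off, C3–OH silylated, ester reduced to CH2OH, two benzoates on, silyl ether off.

Key step: step 1

Remark: 2,2-dimethyl-1,3-dioxole (2) is taken as a purchasable speciality reagent; locants C1–C6 in the text are those of the overview, while systematic names carry their own locants.

**Route**

Step 1
Reactants: 1 methyl 2-oxo-2H-pyran-3-carboxylate; 2 2,2-dimethyl-1,3-dioxole
Product: 3 methyl (1R,2S,6R,7S)-4,4-dimethyl-9-oxo-3,5,8-trioxatricyclo[5.2.2.0(2,6)]undec-10-ene-1-carboxylate (endo cycloadduct)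
Conditions: Cu(OTf)2 (10 mol %), (R,R)-t-Bu-box [(4R,4'R)-2,2'-(propane-2,2-diyl)bis(4-tert-butyl-4,5-dihydro-1,3-oxazole), 11 mol %], 4 Å MS, 2 (1.5 equiv), CH2Cl2, −20 °C; filtration through silica, excess 2 evaporated below 30 °C
Reagents that add atoms: none
Why: Inverse-electron-demand Diels–Alder reaction: the pyrone, chelated through its lactone and ester carbonyl oxygens to the divalent copper bis(oxazoline) complex, acts as an electron-poor diene and takes up the electron-rich, ring-locked cis-enediol acetal in a concerted but asynchronous [4+2] event, the closest known reactions being the copper–bis(oxazoline)- and titanium–BINOL-catalysed cycloadditions of 3-carboalkoxy-2-pyrones with enol ethers. The six-membered carbocycle is closed in an intermolecular [4+2] mode by forming the C3–C4 and C1–C2 bonds together, which dearomatises the pyrone and leaves its O–C(=O) unit as a temporary lactone bridge between C1 and C4. C2 and C3 come out cis because the addition is suprafacial on the Z-locked dioxole, and they sit anti to the lactone bridge because of the endo transition state (acetal oxygens under the diene, the usual preference of enol ethers with this pyrone). The absolute configuration of all four new stereocentres is set by the ligand: on the square-planar chelate model the tert-butyl group of the (R,R)-ligand nearest to the diene covers one face, so the dioxole should add to the Re face of the ester-bearing pyrone carbon (the face on which lactone carbonyl carbon, ester carbon and ring CH run clockwise). The step needs facial and endo selectivity (ligand and secondary overlap) and mono-addition; the latter is secured because the CO2 bridge is retained at −20 °C, so no cyclohexadiene is released while dienophile is present, and regioselectivity is not an issue with the symmetric dioxole.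

Step 2
Reactants: 3 methyl (1R,2S,6R,7S)-4,4-dimethyl-9-oxo-3,5,8-trioxatricyclo[5.2.2.0(2,6)]undec-10-ene-1-carboxylate
Product: 4 methyl (3aS,7aR)-2,2-dimethyl-3a,7a-dihydro-1,3-benzodioxole-4-carboxylate
Conditions: toluene (0.05 M), 90–100 °C, N2
Reagents that add atoms: none
Why: Retro-Diels–Alder extrusion of CO2, the usual thermal fate of pyrone cycloadducts, removes the temporary lactone bridge and unveils the C1=C6–C5=C4 diene conjugated with the ester, while the two bridgehead stereocentres disappear and C2/C3 are untouched.

Step 3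
Reactants: 4 methyl (3aS,7aR)-2,2-dimethyl-3a,7a-dihydro-1,3-benzodioxole-4-carboxylate
Product: 5 methyl (5R,6S)-5,6-dihydroxycyclohexa-1,3-diene-1-carboxylate
Conditions: AcOH–H2O (4:1), rt
Reagents that add atoms: none
Why: Acid-catalysed acetal hydrolysis frees the cis-diol without touching a stereocentre, and the electron-withdrawing ester on the diene is expected to slow the competing acid-catalysed dehydration enough for the acetal to be cleaved selectively.

Step 4
Reactants: 5 methyl (5R,6S)-5,6-dihydroxycyclohexa-1,3-diene-1-carboxylate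
Product: 6 methyl (5R,6S)-5-[(tert-butyldimethylsilyl)oxy]-6-hydroxycyclohexa-1,3-diene-1-carboxylate
Conditions: TBSCl (1.1 equiv), imidazole, DMF, −20 °C
Reagents that add atoms: tert-butyldimethylsilyl chloride CC(C)(C)[Si](C)(C)Cl
Why: Site-selective silylation of the hydroxyl remote from the ring substituent (C3–OH), as known for 3-substituted arene cis-dihydrodiols, since the C2 hydroxyl is flanked by the ester-bearing carbon and hydrogen-bonded to the ester; no stereocentre is formed.

Step 5
Reactants: 6 methyl (5R,6S)-5-[(tert-butyldimethylsilyl)oxy]-6-hydroxycyclohexa-1,3-diene-1-carboxylate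
Product: 7 (1S,6R)-6-[(tert-butyldimethylsilyl)oxy]-2-(hydroxymethyl)cyclohexa-2,4-dien-1-ol
Conditions: i-Bu2AlH (DIBAL-H, 3.5 equiv), CH2Cl2, −78 → −20 °C; aq. potassium sodium tartrate work-up
Reagents that add atoms: none
Why: Hydride reduction of the conjugated ester by 1,2-addition gives the primary allylic alcohol (the free hydroxyl being carried as its aluminium alkoxide), the silyl ether is inert and no stereocentre changes.

Step 6
Reactants: 7 (1S,6R)-6-[(tert-butyldimethylsilyl)oxy]-2-(hydroxymethyl)cyclohexa-2,4-dien-1-ol
Product: 8 (1S,4R,5R,6R)-4-[(tert-butyldimethylsilyl)oxy]-6-(hydroxymethyl)-7-oxabicyclo[4.1.0]hept-2-en-5-ol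
Conditions: VO(acac)2 (5 mol %), t-BuOOH (1.2 equiv, decane), CH2Cl2, 0 °C
Reagents that add atoms: tert-butyl hydroperoxide CC(C)(C)OO
Why: Hydroxyl-directed vanadium-catalysed epoxidation: the vanadate ester of the secondary C2 hydroxyl (chelated with the primary one) should deliver oxygen only to the C1=C6 alkene, which is allylic to both free hydroxyls, and to the face that carries the C2 oxygen, which sets C1 and C6 cis to the C2 and C3 oxygens; the C4=C5 alkene has no free allylic hydroxyl.

Step 7
Reactants: 8 (1S,4R,5R,6R)-4-[(tert-butyldimethylsilyl)oxy]-6-(hydroxymethyl)-7-oxabicyclo[4.1.0]hept-2-en-5-ol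
Product: 9 [(1S,4R,5R,6S)-5-(benzoyloxy)-4-[(tert-butyldimethylsilyl)oxy]-7-oxabicyclo[4.1.0]hept-2-en-6-yl]methyl benzoate
Conditions: BzCl (2.5 equiv), pyridine, DMAP (cat.), CH2Cl2, 0 °C → rt
Reagents that add atoms: benzoyl chloride O=C(Cl)c1ccccc1
Why: DMAP-catalysed acylation of the only two free hydroxyls installs both benzoates in one operation under mildly basic conditions that should leave the vinyl epoxide and the silyl ether intact; no stereocentre is affected.

Step 8
Reactants: 9 [(1S,4R,5R,6S)-5-(benzoyloxy)-4-[(tert-butyldimethylsilyl)oxy]-7-oxabicyclo[4.1.0]hept-2-en-6-yl]methyl benzoate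
Product: 10 [(1S,4R,5R,6S)-5-(benzoyloxy)-4-hydroxy-7-oxabicyclo[4.1.0]hept-2-en-6-yl]methyl benzoate (target)
Conditions: Bu4NF (TBAF)/AcOH (1:1, 2 equiv), THF, 0 °C → rt
Reagents that add atoms: none
Why: Fluoride-mediated desilylation, buffered with acetic acid so that the liberated C3 alkoxide is protonated at once and neither migration of the neighbouring benzoate nor opening of the vinyl epoxide is expected; no stereocentre is affected.

**Compound list**

1 | methyl 2-oxo-2H-pyran-3-carboxylate | COC(=O)C1=CC=COC1=O | starting material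
2 | 2,2-dimethyl-1,3-dioxole | CC1(C)OC=CO1 | starting material
3 | methyl (1R,2S,6R,7S)-4,4-dimethyl-9-oxo-3,5,8-trioxatricyclo[5.2.2.0(2,6)]undec-10-ene-1-carboxylate (endo adduct; acetonide oxygens anti to the lactone bridge) | COC(=O)[C@]12C=C[C@H](OC1=O)[C@H]1OC(C)(C)O[C@H]12 | intermediate
4 | methyl (3aS,7aR)-2,2-dimethyl-3a,7a-dihydro-1,3-benzodioxole-4-carboxylate | COC(=O)C1=CC=C[C@H]2OC(C)(C)O[C@@H]12 | intermediate
5 | methyl (5R,6S)-5,6-dihydroxycyclohexa-1,3-diene-1-carboxylate | COC(=O)C1=CC=C[C@@H](O)[C@H]1O | intermediate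
6 | methyl (5R,6S)-5-[(tert-butyldimethylsilyl)oxy]-6-hydroxycyclohexa-1,3-diene-1-carboxylate | COC(=O)C1=CC=C[C@@H](O[Si](C)(C)C(C)(C)C)[C@H]1O | intermediate
7 | (1S,6R)-6-[(tert-butyldimethylsilyl)oxy]-2-(hydroxymethyl)cyclohexa-2,4-dien-1-ol | OCC1=CC=C[C@@H](O[Si](C)(C)C(C)(C)C)[C@H]1O | intermediate
8 | (1S,4R,5R,6R)-4-[(tert-butyldimethylsilyl)oxy]-6-(hydroxymethyl)-7-oxabicyclo[4.1.0]hept-2-en-5-ol | OC[C@]12O[C@H]1C=C[C@@H](O[Si](C)(C)C(C)(C)C)[C@H]2O | intermediate
9 | [(1S,4R,5R,6S)-5-(benzoyloxy)-4-[(tert-butyldimethylsilyl)oxy]-7-oxabicyclo[4.1.0]hept-2-en-6-yl]methyl benzoate | O=C(OC[C@]12O[C@H]1C=C[C@@H](O[Si](C)(C)C(C)(C)C)[C@H]2OC(=O)c1ccccc1)c1ccccc1 | intermediate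
10 | [(1S,4R,5R,6S)-5-(benzoyloxy)-4-hydroxy-7-oxabicyclo[4.1.0]hept-2-en-6-yl]methyl benzoate | O=C(OC[C@]12O[C@H]1C=C[C@@H](O)[C@H]2OC(=O)c1ccccc1)c1ccccc1 | target

**Step count and risks**

Total step count: 8. Longest linear sequence: 8 steps (from 1 and 2).

Steps most likely to fail:

Step 1. What may go wrong: Lewis-acid-induced oligomerisation of the enol acetal, slow cycloaddition of the 1,2-disubstituted dienophile, or low or reversed facial discrimination by the catalyst. The fallback sets out from 1 (with 2) and returns at 6. The cycloaddition is run without metal under high pressure (about 12 kbar, CH2Cl2, rt), which should give the endo adduct as the racemate, racemic methyl (1R*,2S*,6R*,7S*)-4,4-dimethyl-9-oxo-3,5,8-trioxatricyclo[5.2.2.0(2,6)]undec-10-ene-1-carboxylate F1. CO2 extrusion as in step 2 then gives racemic methyl cis-2,2-dimethyl-3a,7a-dihydro-1,3-benzodioxole-4-carboxylate F2, and hydrolysis as in step 3 gives racemic methyl cis-5,6-dihydroxycyclohexa-1,3-diene-1-carboxylate F3. The silylation is then run as a catalytic kinetic resolution (TBSCl, i-Pr2NEt, amino-acid-derived chiral N-methylimidazole silylation catalyst, THF, −40 °C, stopped near half conversion), a known enantio- and site-selective silylation of syn-1,2-diols. The catalyst antipode is chosen that silylates the (5R,6S) diol at its less hindered hydroxyl to give 6. The unreacted antipode, methyl (5S,6R)-5,6-dihydroxycyclohexa-1,3-diene-1-carboxylate F4, is separated by chromatography.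

Step 3. What may go wrong: acid-catalysed dehydration of the liberated cis-dihydrodiol (aromatisation to a hydroxybenzoate) competing with acetal cleavage. The fallback sets out from 3 and returns at 5. The acetonide is cleaved before any diene exists, on the bridged lactone (TFA–H2O 9:1, 0 °C), to give methyl (1S,4R,7S,8S)-7,8-dihydroxy-3-oxo-2-oxabicyclo[2.2.2]oct-5-ene-4-carboxylate F5. CO2 is then expelled under neutral conditions (1,4-dioxane, 90 °C) to give 5 without contact between diene and acid.

Step 6. What may go wrong: oxygen transfer to the C4=C5 alkene, delivery to the wrong face when the primary hydroxyl alone directs, or Lewis-acid-triggered aromatisation of the electron-rich diene diol. The fallback sets out from 7 and returns at 9. The primary hydroxyl is benzoylated first (BzCl 1.05 equiv, 2,4,6-collidine, CH2Cl2, −40 °C) to give [(5R,6S)-5-[(tert-butyldimethylsilyl)oxy]-6-hydroxycyclohexa-1,3-dien-1-yl]methyl benzoate F6. The one remaining hydroxyl (on C2) then directs a buffered peracid epoxidation (mCPBA, NaHCO3, CH2Cl2, 0 °C) of the adjacent trisubstituted alkene from its own face to give [(1S,4R,5R,6R)-4-[(tert-butyldimethylsilyl)oxy]-5-hydroxy-7-oxabicyclo[4.1.0]hept-2-en-6-yl]methyl benzoate F7. Benzoylation of that hydroxyl (BzCl, pyridine, DMAP, CH2Cl2) gives 9.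

**Further compounds**

F1 | step 1 | racemic methyl (1R*,2S*,6R*,7S*)-4,4-dimethyl-9-oxo-3,5,8-trioxatricyclo[5.2.2.0(2,6)]undec-10-ene-1-carboxylate | COC(=O)[C@]12C=C[C@H](OC1=O)[C@H]1OC(C)(C)O[C@H]12.COC(=O)[C@@]12C=C[C@@H](OC1=O)[C@@H]1OC(C)(C)O[C@@H]12
F2 | step 1 | racemic methyl cis-2,2-dimethyl-3a,7a-dihydro-1,3-benzodioxole-4-carboxylate | COC(=O)C1=CC=C[C@H]2OC(C)(C)O[C@@H]12.COC(=O)C1=CC=C[C@@H]2OC(C)(C)O[C@H]12
F3 | step 1 | racemic methyl cis-5,6-dihydroxycyclohexa-1,3-diene-1-carboxylate | COC(=O)C1=CC=C[C@@H](O)[C@H]1O.COC(=O)C1=CC=C[C@H](O)[C@@H]1O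
F4 | step 1 | methyl (5S,6R)-5,6-dihydroxycyclohexa-1,3-diene-1-carboxylate | COC(=O)C1=CC=C[C@H](O)[C@@H]1O
F5 | step 3 | methyl (1S,4R,7S,8S)-7,8-dihydroxy-3-oxo-2-oxabicyclo[2.2.2]oct-5-ene-4-carboxylate | COC(=O)[C@]12C=C[C@H](OC1=O)[C@@H](O)[C@H]2O
F6 | step 6 | [(5R,6S)-5-[(tert-butyldimethylsilyl)oxy]-6-hydroxycyclohexa-1,3-dien-1-yl]methyl benzoate | O=C(OCC1=CC=C[C@@H](O[Si](C)(C)C(C)(C)C)[C@H]1O)c1ccccc1
F7 | step 6 | [(1S,4R,5R,6R)-4-[(tert-butyldimethylsilyl)oxy]-5-hydroxy-7-oxabicyclo[4.1.0]hept-2-en-6-yl]methyl benzoate | O=C(OC[C@]12O[C@H]1C=C[C@@H](O[Si](C)(C)C(C)(C)C)[C@H]2O)c1ccccc1
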